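The oxolane ring (O1, C2 bearing the aryl group, C3, C4 bearing the benzyl group, C5) is cut at O1–C2 and C3–C4, and the benzylic carbon on C4 is cut from its arene. O1, C5, C4 and that benzylic carbon then map onto one propargyl alcohol unit on which all three bonds converge. One palladium-catalysed three-component cascade (oxa-Michael addition, 5-exo-dig carbopalladation, aryl–vinyl reductive elimination) should close the ring, attach the second arene and set C2, a chiral bisphosphine selecting between equilibrating alkoxide adducts. The precursors are propargyl alcohol, a benzyl-protected vanillylidene malonate and benzyl-protected 4-iodoguaiacol. The C3 and C4 configurations and the caffeate follow by known steps.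

Key step: step 3

Remark: the target is the (2R,3S,4S) isomer (aryl and CH2O trans, CH2O and benzyl cis). The sense of induction of a chiral ligand in step 3 cannot be predicted, so DTBM-SEGPHOS stands for whichever enantiomer of the ligand is found to favour (2S)-9.

Step 1
Reactants: 1 4-(benzyloxy)-3-methoxybenzaldehyde; 2 dimethyl malonate
Product: 3 dimethyl 2-{[4-(benzyloxy)-3-methoxyphenyl]methylidene}propanedioate
Conditions: piperidine (cat.), AcOH (cat.), toluene, reflux, Dean–Stark trap
Reagents that add atoms: none
Why: Knoevenagel condensation of a non-enolisable aldehyde with the doubly activated methylene is driven to completion by azeotropic removal of water, and the symmetric malonate gives one alkene with no stereochemical issue.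

Step 2
Reactants: 4 4-iodo-2-methoxyphenol
Product: 5 1-(benzyloxy)-4-iodo-2-methoxybenzene
Conditions: BnBr, K2CO3, DMF, 20 °C
Reagents that add atoms: benzyl bromide, BrCc1ccccc1
Why: Williamson ether synthesis, in which the phenoxide formed with K2CO3 displaces bromide from the benzylic halide by SN2 attack while the aryl iodide stays inert.

Step 3
Reactants: 6 propargyl alcohol; 3 dimethyl 2-{[4-(benzyloxy)-3-methoxyphenyl]methylidene}propanedioate; 5 1-(benzyloxy)-4-iodo-2-methoxybenzene
Product: 9 dimethyl (2S,4Z)-2-[4-(benzyloxy)-3-methoxyphenyl]-4-{[4-(benzyloxy)-3-methoxyphenyl]methylidene}oxolane-3,3-dicarboxylate, via lithium prop-2-yn-1-olate 7 (not isolated), via racemic lithium malonate enolate adduct 8 (not isolated)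
Conditions: 6 (1.2 equiv), n-BuLi (1.1 equiv), THF, 0 °C; then 3, 5 (1.2 equiv), Pd(dba)2 (5 mol %), DTBM-SEGPHOS (6 mol %), THF/DMSO, 20 °C
Reagents that add atoms: none
Why: Proposed new method: the lithium alkoxide 7 adds reversibly to the benzylidene malonate 3 (oxa-Michael addition, O1–C2) to give the racemic, rapidly interconverting malonate enolate 8, while oxidative addition of 5 to the zerovalent palladium–bisphosphine complex gives an arylpalladium iodide that, after loss of iodide to lithium, binds the alkyne of 8; the enolate carbon then attacks the internal alkyne carbon on the face opposite palladium (C3–C4), and reductive elimination from the resulting aryl(vinyl)palladium joins the arene to the exocyclic carbon and returns zerovalent palladium. The closest known reaction type is the racemic palladium-mediated three-component coupling of propargyl alkoxides, alkylidene malonates and aryl halides, and the closest enantioselective relative is the Conia-ene-type cyclisation of 1,3-dicarbonyl enolates onto alkynes bound to cationic divalent palladium–bisphosphine complexes. The oxolane ring is closed in the 5-exo-dig mode, which the O–CH2 tether between C2 and the terminal alkyne enforces. C2 is formed without control in the reversible oxa-Michael step and is fixed in the ring closure, where the chiral pocket of the ligand around the alkyne-bound palladium is expected to let one enantiomer of 8 cyclise faster than the other while both keep interconverting (dynamic kinetic resolution, catalyst control), and it cannot revert afterwards because C3 has become quaternary. The (Z) geometry follows from the anti addition of carbon and palladium across the alkyne and from reductive elimination with retention. The step needs the cascade to outrun direct alkynylation of 5 at the alkyne terminus and any ligand-free racemic closure, which the soft, doubly ester-stabilised carbanion (unreactive toward the free alkyne at 20 °C), the slight deficit of base relative to 6 and the preformed ligated catalyst are meant to secure, and it needs the retro-oxa-Michael step to be faster than ring closure, which the electron-rich aryl group of the acceptor favours.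

Step 4
Reactants: 9 dimethyl (2S,4Z)-2-[4-(benzyloxy)-3-methoxyphenyl]-4-{[4-(benzyloxy)-3-methoxyphenyl]methylidene}oxolane-3,3-dicarboxylate
Product: 10 methyl (2R,3R,4Z)-2-[4-(benzyloxy)-3-methoxyphenyl]-4-{[4-(benzyloxy)-3-methoxyphenyl]methylidene}oxolane-3-carboxylate
Conditions: LiCl (3 equiv), H2O (3 equiv), DMSO, 130 °C
Reagents that add atoms: none
Why: Krapcho dealkoxycarbonylation, in which chloride removes one ester methyl group by SN2 attack and the carboxylate loses CO2 to a dienolate that is protonated at C3, should leave the styrene-type exocyclic alkene and C2 untouched and, because C3 stays epimerisable under the reaction conditions, should settle the remaining ester trans to the C2 aryl group (thermodynamic control, C3 R).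

Step 5
Reactants: 10 methyl (2R,3R,4Z)-2-[4-(benzyloxy)-3-methoxyphenyl]-4-{[4-(benzyloxy)-3-methoxyphenyl]methylidene}oxolane-3-carboxylate
Product: 11 methyl (2R,3R,4S)-2-(4-hydroxy-3-methoxyphenyl)-4-(4-hydroxy-3-methoxybenzyl)oxolane-3-carboxylate
Conditions: H2 (1 atm), 10% Pd/C (palladium on carbon), EtOAc/MeOH, 20 °C
Reagents that add atoms: none
Why: Heterogeneous catalytic hydrogenation combined with hydrogenolysis of both benzyl aryl ethers: the alkene should bind to the palladium surface through the face opposite the adjacent C3 ester, so that both hydrogens arrive anti to the ester and the new benzyl group at C4 ends up cis to it (C4 S, substrate control), while the cyclic benzylic C2–O1 bond is expected to survive neutral conditions at one atmosphere.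

Step 6
Reactants: 11 methyl (2R,3R,4S)-2-(4-hydroxy-3-methoxyphenyl)-4-(4-hydroxy-3-methoxybenzyl)oxolane-3-carboxylate
Product: 12 (2R,3S,4S)-lariciresinol
Conditions: LiAlH4 (3 equiv), THF, 0 °C to 20 °C; aq. potassium sodium tartrate (KNaC4H4O6)
Reagents that add atoms: none
Why: Hydride reduction of the ester by LiAlH4, used in excess because the two phenols consume hydride as aluminium phenoxides, gives the primary alcohol without touching C2, C3 or C4, and the tartrate work-up avoids the acid that could ionise the benzylic ether.

Step 7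
Reactants: 13 caffeic acid
Product: 14 (E)-3-(3,4-diacetoxyphenyl)prop-2-enoic acid
Conditions: Ac2O, pyridine, 20 °C; then H2O, aq. HCl
Reagents that add atoms: acetic anhydride, CC(=O)OC(C)=O
Why: O-Acetylation of the two phenols by acyl transfer from the anhydride under pyridine catalysis, with any mixed anhydride at the carboxyl group hydrolysed again in the aqueous work-up.

Step 8
Reactants: 12 (2R,3S,4S)-lariciresinol; 14 (E)-3-(3,4-diacetoxyphenyl)prop-2-enoic acid
Product: 15 [(2R,3S,4S)-2-(4-hydroxy-3-methoxyphenyl)-4-(4-hydroxy-3-methoxybenzyl)oxolan-3-yl]methyl (E)-3-(3,4-diacetoxyphenyl)prop-2-enoate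
Conditions: PPh3, DIAD, THF, 0 °C to 20 °C
Reagents that add atoms: none
Why: Mitsunobu esterification, in which only the aliphatic primary hydroxyl is activated as an alkoxyphosphonium ion and is displaced by the carboxylate of the far more acidic 14 while the two phenols stay spectators, touches no stereocentre because the carbinol carbon is a CH2 group.

Step 9
Reactants: 15 [(2R,3S,4S)-2-(4-hydroxy-3-methoxyphenyl)-4-(4-hydroxy-3-methoxybenzyl)oxolan-3-yl]methyl (E)-3-(3,4-diacetoxyphenyl)prop-2-enoate
Product: 16 [(2R,3S,4S)-2-(4-hydroxy-3-methoxyphenyl)-4-(4-hydroxy-3-methoxybenzyl)oxolan-3-yl]methyl (E)-3-(3,4-dihydroxyphenyl)prop-2-enoate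
Conditions: N2H4·H2O (2.2 equiv), THF/MeOH, 0 °C, argon
Reagents that add atoms: none
Why: Chemoselective hydrazinolysis of the aryl acetates, which carry phenoxide leaving groups and are cleaved much faster than the conjugated alkyl caffeate, should release the catechol at 0 °C without ester cleavage, conjugate addition or epimerisation.

Compound list
1 | 4-(benzyloxy)-3-methoxybenzaldehyde (O-benzylvanillin) | COc1cc(C=O)ccc1OCc1ccccc1 | starting material
2 | dimethyl malonate | COC(=O)CC(=O)OC | starting material
3 | dimethyl 2-{[4-(benzyloxy)-3-methoxyphenyl]methylidene}propanedioate | COC(=O)C(=Cc1ccc(OCc2ccccc2)c(OC)c1)C(=O)OC | intermediate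
4 | 4-iodo-2-methoxyphenol | COc1cc(I)ccc1O | starting material
5 | 1-(benzyloxy)-4-iodo-2-methoxybenzene | COc1cc(I)ccc1OCc1ccccc1 | intermediate
6 | propargyl alcohol (prop-2-yn-1-ol) | C#CCO | starting material
7 | lithium prop-2-yn-1-olate (not isolated) | [Li+].[O-]CC#C | intermediate
8 | lithium salt of the malonate carbanion of dimethyl 2-{[4-(benzyloxy)-3-methoxyphenyl](prop-2-yn-1-yloxy)methyl}propanedioate, racemic and equilibrating (not isolated) | [Li+].COC(=O)[C-](C(=O)OC)C(OCC#C)c1ccc(OCc2ccccc2)c(OC)c1 | intermediate
9 | dimethyl (2S,4Z)-2-[4-(benzyloxy)-3-methoxyphenyl]-4-{[4-(benzyloxy)-3-methoxyphenyl]methylidene}oxolane-3,3-dicarboxylate (C2 arranged in space as in the target; the descriptor is S here because C3 outranks the aryl carbon) | COc1cc(/C=C2\CO[C@@H](c3ccc(OCc4ccccc4)c(OC)c3)C2(C(=O)OC)C(=O)OC)ccc1OCc1ccccc1 | intermediate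
10 | methyl (2R,3R,4Z)-2-[4-(benzyloxy)-3-methoxyphenyl]-4-{[4-(benzyloxy)-3-methoxyphenyl]methylidene}oxolane-3-carboxylate (aryl and ester trans; C2 not inverted, only re-ranked) | COc1cc(/C=C2\CO[C@@H](c3ccc(OCc4ccccc4)c(OC)c3)[C@@H]2C(=O)OC)ccc1OCc1ccccc1 | intermediate
11 | methyl (2R,3R,4S)-2-(4-hydroxy-3-methoxyphenyl)-4-(4-hydroxy-3-methoxybenzyl)oxolane-3-carboxylate (aryl and ester trans, ester and benzyl cis) | COc1cc(C[C@@H]2CO[C@@H](c3ccc(O)c(OC)c3)[C@@H]2C(=O)OC)ccc1O | intermediate
12 | (2R,3S,4S)-lariciresinol, [(2R,3S,4S)-2-(4-hydroxy-3-methoxyphenyl)-4-(4-hydroxy-3-methoxybenzyl)oxolan-3-yl]methanol | COc1cc(C[C@@H]2CO[C@@H](c3ccc(O)c(OC)c3)[C@@H]2CO)ccc1O | intermediate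
13 | caffeic acid | O=C(O)/C=C/c1ccc(O)c(O)c1 | starting material
14 | (E)-3-(3,4-diacetoxyphenyl)prop-2-enoic acid | CC(=O)Oc1ccc(/C=C/C(=O)O)cc1OC(C)=O | intermediate
15 | [(2R,3S,4S)-2-(4-hydroxy-3-methoxyphenyl)-4-(4-hydroxy-3-methoxybenzyl)oxolan-3-yl]methyl (E)-3-(3,4-diacetoxyphenyl)prop-2-enoate | COc1cc(C[C@@H]2CO[C@@H](c3ccc(O)c(OC)c3)[C@@H]2COC(=O)/C=C/c2ccc(OC(C)=O)c(OC(C)=O)c2)ccc1O | intermediate
16 | [(2R,3S,4S)-2-(4-hydroxy-3-methoxyphenyl)-4-(4-hydroxy-3-methoxybenzyl)oxolan-3-yl]methyl (E)-3-(3,4-dihydroxyphenyl)prop-2-enoate (CNP0132883.1) | COc1cc(C[C@@H]2CO[C@@H](c3ccc(O)c(OC)c3)[C@@H]2COC(=O)/C=C/c2ccc(O)c(O)c2)ccc1O | target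

Total step count: 9
Longest linear sequence: 7 steps (steps 1, 3, 4, 5, 6, 8, 9)

Steps most likely to fail

Step 3. The ring closure may discriminate too weakly between the two interconverting enantiomers of 8, or direct alkynylation of 5 may consume the catalyst. Fallback: setting out from 3, 5 and 6, the coupling is run under the known achiral conditions (lithium alkoxide of 6, PdCl2(PPh3)2 reduced in the flask by n-BuLi to zerovalent palladium, THF/DMSO, 20 °C). This should give racemic dimethyl (4Z)-2-[4-(benzyloxy)-3-methoxyphenyl]-4-{[4-(benzyloxy)-3-methoxyphenyl]methylidene}oxolane-3,3-dicarboxylate F1. F1 is resolved by preparative chromatography on a chiral stationary phase (cellulose tris(3,5-dimethylphenylcarbamate), supercritical CO2/MeOH). The (2S) enantiomer is 9, where the route is rejoined, and the unwanted dimethyl (2R,4Z)-2-[4-(benzyloxy)-3-methoxyphenyl]-4-{[4-(benzyloxy)-3-methoxyphenyl]methylidene}oxolane-3,3-dicarboxylate F2 is set aside.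

Step 5. Hydrogen may be delivered with poor facial selectivity to the exocyclic alkene, the alkene may migrate into the ring on the catalyst, or the C2–O1 benzylic bond may be hydrogenolysed. Fallback: setting out from 10, the ester is reduced with i-Bu2AlH (CH2Cl2, −78 °C) to [(2R,3S,4Z)-2-[4-(benzyloxy)-3-methoxyphenyl]-4-{[4-(benzyloxy)-3-methoxyphenyl]methylidene}oxolan-3-yl]methanol F3. F3 is silylated (TBDPSCl, imidazole, DMF) to tert-butyl{[(2R,3S,4Z)-2-[4-(benzyloxy)-3-methoxyphenyl]-4-{[4-(benzyloxy)-3-methoxyphenyl]methylidene}oxolan-3-yl]methoxy}diphenylsilane F4. The much bulkier silyloxymethyl group now screens its own face, so hydrogenation over 10% Pd/C (1 atm H2, EtOAc) should give (2R,3S,4S)-3-[(tert-butyldiphenylsilyloxy)methyl]-2-(4-hydroxy-3-methoxyphenyl)-4-(4-hydroxy-3-methoxybenzyl)oxolane F5. Bu4NF buffered with AcOH in THF then removes the silyl group to give 12, where the route is rejoined with 11 bypassed.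

Step 4. The exocyclic alkene may migrate into conjugation with the ester, or the C2 configuration may erode through reversible ring opening of the hot ester enolate. Fallback: setting out from 9, one ester is saponified (KOH, 1.05 equiv, MeOH/THF/H2O, 20 °C), expected at the ester on the face remote from the C2 aryl group. This should give (2S,3S,4Z)-2-[4-(benzyloxy)-3-methoxyphenyl]-4-{[4-(benzyloxy)-3-methoxyphenyl]methylidene}-3-(methoxycarbonyl)oxolane-3-carboxylic acid F6. F6 is decarboxylated under mild, halide-free conditions (Cu2O cat., MeCN, reflux), with brief equilibration at C3 by catalytic Et3N if needed, to give 10, where the route is rejoined.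

Further compounds
F1 | step 3 | racemic dimethyl (4Z)-2-[4-(benzyloxy)-3-methoxyphenyl]-4-{[4-(benzyloxy)-3-methoxyphenyl]methylidene}oxolane-3,3-dicarboxylate | COc1cc(/C=C2\COC(c3ccc(OCc4ccccc4)c(OC)c3)C2(C(=O)OC)C(=O)OC)ccc1OCc1ccccc1
F2 | step 3 | dimethyl (2R,4Z)-2-[4-(benzyloxy)-3-methoxyphenyl]-4-{[4-(benzyloxy)-3-methoxyphenyl]methylidene}oxolane-3,3-dicarboxylate | COc1cc(/C=C2\CO[C@H](c3ccc(OCc4ccccc4)c(OC)c3)C2(C(=O)OC)C(=O)OC)ccc1OCc1ccccc1
F3 | step 5 | [(2R,3S,4Z)-2-[4-(benzyloxy)-3-methoxyphenyl]-4-{[4-(benzyloxy)-3-methoxyphenyl]methylidene}oxolan-3-yl]methanol | COc1cc(/C=C2\CO[C@@H](c3ccc(OCc4ccccc4)c(OC)c3)[C@@H]2CO)ccc1OCc1ccccc1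
F4 | step 5 | tert-butyl{[(2R,3S,4Z)-2-[4-(benzyloxy)-3-methoxyphenyl]-4-{[4-(benzyloxy)-3-methoxyphenyl]methylidene}oxolan-3-yl]methoxy}diphenylsilane | COc1cc(/C=C2\CO[C@@H](c3ccc(OCc4ccccc4)c(OC)c3)[C@@H]2CO[Si](c5ccccc5)(c5ccccc5)C(C)(C)C)ccc1OCc1ccccc1
F5 | step 5 | (2R,3S,4S)-3-[(tert-butyldiphenylsilyloxy)methyl]-2-(4-hydroxy-3-methoxyphenyl)-4-(4-hydroxy-3-methoxybenzyl)oxolane | COc1cc(C[C@@H]2CO[C@@H](c3ccc(O)c(OC)c3)[C@@H]2CO[Si](c4ccccc4)(c4ccccc4)C(C)(C)C)ccc1O
F6 | step 4 | (2S,3S,4Z)-2-[4-(benzyloxy)-3-methoxyphenyl]-4-{[4-(benzyloxy)-3-methoxyphenyl]methylidene}-3-(methoxycarbonyl)oxolane-3-carboxylic acid | COc1cc(/C=C2\CO[C@@H](c3ccc(OCc4ccccc4)c(OC)c3)[C@@]2(C(=O)O)C(=O)OC)ccc1OCc1ccccc1
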